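The readings stem from a simulated flask on assumed constants, and the scatter is random.

The product is judged per chain: the average is monomer in chains divided by chains begun, living and dead together. A forecast therefore needs a count of chains, which the earlier runs do not show.

common to all: free monomer 0.59 M; transfer agent 0.177 M; impurity 15 mM

| run | initiator | remark | time |
|---|---|---|---|
| birch | 31 mM | run made earlier |  |
| alder | 110 mM | run made earlier |  |
| south | 50 mM |  | 4.0 min |
| south-east | 150 mM |  | 4.0 min |

| run | time / s | monomer in chains / % |
|---|---|---|
| birch | 15.0 | 20.2 |
| birch | 30.0 | 35.2 |
| birch | 50.0 | 50.0 |
| birch | 60.0 | 56.6 |
| birch | 80.0 | 64.6 |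
| birch | 90.0 | 66.3 |
| birch | 120 | 71.2 |
| alder | 15.0 | 67.7 |
| alder | 30.0 | 88.0 |
| alder | 50.0 | 96.5 |
| alder | 60.0 | 95.5 |
| alder | 80.0 | 96.0 |
| alder | 90.0 | 97.7 |
| alder | 120 | 98.2 |

(readings scatter by 1 percentage point)

- which of the two ends with the longer chains by the average number of monomer units in a chain (chains begun, living or dead) ("neither" if they lie within 10%) (south / south-east / neither)
- average number of monomer units in a chain (chains begun, living or dead) at the end, south
- average number of monomer units in a chain (chains begun, living or dead) at the end, south-east

- the average divides the monomer in chains by the number of chains begun, living and dead together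
- the numbers in the tables scatter with a standard deviation of 1 percentage point
- what may be going on: initiator + impurity -> spent initiator; free monomer + living end -> monomer in chains + living end; living end + transfer agent -> dead chain; free monomer -> decomposition product; free monomer + initiator -> living end + monomer in chains; free monomer -> uncatalysed product
- the earlier runs do not show the number of chains; that part of a forecast is a guess

Two ways reach the ratio of living ends in alder to those in birch. The first readings, taken as first-order loss of free monomer, give 0.0753 s⁻¹ in alder and 0.0150 s⁻¹ in birch, a ratio of 5.01. The initiator charges give 3.55, so the two ways part. Taking the impurity charge off each initiator charge gives 5.94, which lies nearer the reading. The raw charge is thus the one that cheats, although a gap remains between the reading and the corrected ratio, and each reading carries its scatter of 1 percentage point.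

The quantity to carry is the chain count, initiator charge less impurity charge 35.0 mM in south and 135 mM in south-east. My own reckoning scales alder's rate to south's count, which gives free monomer a half-life of 25.0 s, shorter than the 4.0 min allowed. Charged monomer over the count then gives estimates of 16.9 in south and 4.37 in south-east, so south has the longer chains.

The forecast, “Assuming all surviving initiator starts chains”, names south, with 15.3 in south and 4.3 in south-east.

The flask gives south, with 15.9 in south and 4.52 in south-east.

    initiator + impurity → spent initiator (k = 38.0 M⁻¹ s⁻¹)
    free monomer + living end → monomer in chains + living end, rate k2*[living end]*[free monomer] (k = 0.871 M⁻¹ s⁻¹)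
    living end + transfer agent → dead chain (kL = 0.0175 M⁻¹ s⁻¹)
    free monomer → decomposition product (k = 3.27 × 10⁻⁶ s⁻¹)
    free monomer + initiator → living end + monomer in chains (k = 0.533 M⁻¹ s⁻¹)
    free monomer → uncatalysed product (k = 0.00142 s⁻¹)

In south, initiator stood at 0% of its charge by 2.00 min while free monomer fell to 3.89%, and at 4.00 min living ends and dead chains summed to 35.1 mM, close to the count. In south-east, free monomer stood at 0% by 2.00 min with 4.20% of the initiator unused, and chains summed to 129 mM at 4.00 min. In the neighbour flask with 0.60 M of initiator, the count of 585 mM gives an estimate of 1.01, but free monomer, the limiting reagent there, fell to 0% with 42% of the initiator left, and the average stood at 1.77.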